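The route rests on disconnecting the O1–C8a aryl ether bond of the chroman. The C8 ketone of ring A is ortho to C8a and C7 and para to C5, so a fluorine at C8a is displaced by the tethered tertiary C2 alkoxide; this single intramolecular nucleophilic aromatic substitution forms O1–C8a and closes the pyran ring without touching either stereocentre. Its precursor is a fully substituted 2,6-difluorobenzophenone: ring A carries F at C8a and C7, OMe at C5, the (2R)-configured C10 side chain at C6, and at C4a a (2R)-2-(methoxymethoxy)-3-hydroxy-3-methylbutyl chain whose free tertiary hydroxyl is the nucleophile; ring B is MOM-protected.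

Key step: step 14

Remarks on the chemistry (assumptions):
- Compound 1 is taken as the purchasable (1S,4R)-p-mentha-2,8-dien-1-ol, the cannabinoid building block made from (R)-limonene. Its C1 centre is destroyed in step 2, so the C1 epimer or a mixture serves equally; only the (4R) centre matters.
- The side-chain stereocentre keeps one spatial arrangement from 1 to 28. Its descriptor reads S in 3–6 and R once the aryl carbon is attached, and 4R in 1 reads 5S in 2, only because the CIP priorities change.
- The stereodescriptors of 23 and 25 were checked against the target: C3 and the side-chain centre are both R in all three, so no structure needed correcting.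
- The free tertiary/protected secondary oxygen pattern of 23 is obtained from the order of events (MOM ether on an α-hydroxy ester, then MeMgBr), not from selective protection of a diol.
- The C10 electrophile is used as the primary triflate, not the iodide, so that the ortho-fluoroaryllithium can be alkylated at −78 °C.

Step 1
Reactants: 1 (1S,4R)-1-methyl-4-(prop-1-en-2-yl)cyclohex-2-en-1-ol
Product: 2 (1R,2S,5S,6R)-2-methyl-5-(prop-1-en-2-yl)-7-oxabicyclo[4.1.0]heptan-2-ol
Conditions: VO(acac)2 (2 mol %), t-BuOOH (1.5 equiv), CH2Cl2, 0 °C → rt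
Reagents that add atoms: tert-butyl hydroperoxide, CC(C)(C)OO
Why: Hydroxyl-directed vanadium-catalysed epoxidation should deliver oxygen to the allylic C2=C3 bond from the face of the tertiary hydroxyl and leave the remote isopropenyl group alone; the two new epoxide centres (cis to OH) are erased in step 2.

Step 2
Reactants: 2 (1R,2S,5S,6R)-2-methyl-5-(prop-1-en-2-yl)-7-oxabicyclo[4.1.0]heptan-2-ol
Product: 4 (5S)-6-hydroxy-5-(prop-1-en-2-yl)hexan-2-one, via keto aldehyde 3 (not isolated)
Conditions: H5IO6 (2.5 equiv), THF/H2O, 0 °C; extractive work-up; then NaBH4 (0.5 equiv), CH2Cl2/EtOH, −78 °C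
Reagents that add atoms: water, O (expected to open the epoxide at the carbon distal to the carbinol, which becomes the CH2OH carbon)
Why: Periodic acid should open the epoxide hydrolytically and cleave the resulting 1,2,3-triol twice (Malaprade glycol cleavage), excising the middle carbon as formic acid, and borohydride at −78 °C should reduce the α-branched aldehyde chemoselectively beside the methyl ketone before it can enolise, so the isopropenyl-bearing centre of 1 is carried through unchanged.

Step 3
Reactants: 4 (5S)-6-hydroxy-5-(prop-1-en-2-yl)hexan-2-one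
Product: 5 (2S)-5-methyl-2-(prop-1-en-2-yl)hex-5-en-1-ol
Conditions: Ph3PCH3Br (2.5 equiv), KOt-Bu (2.4 equiv), THF, 0 °C → rt
Reagents that add atoms: methyltriphenylphosphonium bromide, C[P+](c1ccccc1)(c1ccccc1)c1ccccc1.[Br-]
Why: Wittig methylenation of the methyl ketone with excess ylide (one equivalent is spent on the hydroxyl) should install the second 1,1-disubstituted alkene, and the stereocentre, γ to the carbonyl, cannot epimerise.

Step 4
Reactants: 5 (2S)-5-methyl-2-(prop-1-en-2-yl)hex-5-en-1-ol
Product: 6 (2S)-5-methyl-2-(prop-1-en-2-yl)hex-5-en-1-yl trifluoromethanesulfonate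
Conditions: Tf2O (1.15 equiv), pyridine (1.3 equiv), CH2Cl2, −78 → −40 °C; cold work-up, used at once
Reagents that add atoms: trifluoromethanesulfonic anhydride, O=S(=O)(OS(=O)(=O)C(F)(F)F)C(F)(F)F
Why: O-Sulfonylation of the primary alcohol at low temperature should give the primary triflate, a far faster SN2 partner for an aryllithium than the β-branched iodide, and the C–O bond at the stereocentre's neighbour is not broken.

Step 5
Reactants: 7 methyl 3-hydroxybenzoate
Product: 8 methyl 3-(methoxymethoxy)benzoate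
Conditions: MeOCH2Cl (1.5 equiv), i-Pr2NEt (2 equiv), CH2Cl2, 0 °C → rt
Reagents that add atoms: chloromethyl methyl ether, COCCl
Why: O-Alkylation of the phenol with chloromethyl methyl ether (MOM protection) should give an acetal that withstands the organometallic and strongly basic steps ahead.

Step 6
Reactants: 8 methyl 3-(methoxymethoxy)benzoate
Product: 9 N-methoxy-3-(methoxymethoxy)-N-methylbenzamide
Conditions: MeNH(OMe)·HCl (1.5 equiv), i-PrMgCl (3 equiv), THF, −20 → 0 °C
Reagents that add atoms: N,O-dimethylhydroxylamine hydrochloride, CNOC.Cl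
Why: Aminolysis of the methyl ester by the chloromagnesium amide of N,O-dimethylhydroxylamine (Weinreb amide formation) should proceed at low temperature without touching the aryl MOM ether.

Step 7
Reactants: 10 3,5-difluoroanisole
Product: 12 (2,6-difluoro-4-methoxyphenyl)trimethylsilane, via aryllithium 11 (not isolated)
Conditions: n-BuLi (1.05 equiv), THF, −78 °C; Me3SiCl (1.2 equiv), −78 °C → rt
Reagents that add atoms: chlorotrimethylsilane, C[Si](C)(C)Cl
Why: Directed ortho-metalation should occur at the most acidic ring position, between the two fluorines, and silylation blocks this future ketone carbon so that later lithiations must take place between fluorine and methoxy.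

Step 8
Reactants: 12 (2,6-difluoro-4-methoxyphenyl)trimethylsilane; 6 (2S)-5-methyl-2-(prop-1-en-2-yl)hex-5-en-1-yl trifluoromethanesulfonate
Product: 14 {2,6-difluoro-4-methoxy-3-[(2R)-5-methyl-2-(prop-1-en-2-yl)hex-5-en-1-yl]phenyl}trimethylsilane, via aryllithium 13 (not isolated)
Conditions: 12 (1.5 equiv), s-BuLi (1.4 equiv), THF, −78 °C; then 6 (1.0 equiv), −78 → −40 °C
Reagents that add atoms: none
Why: With the position between the fluorines blocked, s-BuLi should metalate the site flanked by F and OMe (directed ortho-metalation) and the aryllithium, used in excess, should be alkylated by the primary triflate in an SN2 reaction below the temperature at which ortho-fluoroaryllithiums lose LiF; the stereocentre is β to the reacting carbon and is not involved.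

Step 9
Reactants: 14 {2,6-difluoro-4-methoxy-3-[(2R)-5-methyl-2-(prop-1-en-2-yl)hex-5-en-1-yl]phenyl}trimethylsilane; 15 methyl (2R)-oxirane-2-carboxylate
Product: 18 methyl (2R)-3-{2,4-difluoro-6-methoxy-5-[(2R)-5-methyl-2-(prop-1-en-2-yl)hex-5-en-1-yl]-3-(trimethylsilyl)phenyl}-2-hydroxypropanoate, via aryllithium 16 (not isolated), via arylmagnesium bromide 17 (not isolated)
Conditions: s-BuLi (1.0 equiv), THF, −78 °C; MgBr2·OEt2 (1.2 equiv), −78 → −40 °C; CuI (10 mol %), 15 (1.5 equiv), −40 → −15 °C
Reagents that add atoms: none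
Why: The last ring hydrogen, again between F and OMe, should be lithiated, transmetalated to the thermally more robust Grignard reagent and added to the terminal carbon of the glycidate under CuI catalysis (copper-catalysed epoxide opening), which tolerates the ester and leaves the epoxide C2 centre, the future C3, untouched.

Step 10
Reactants: 18 methyl (2R)-3-{2,4-difluoro-6-methoxy-5-[(2R)-5-methyl-2-(prop-1-en-2-yl)hex-5-en-1-yl]-3-(trimethylsilyl)phenyl}-2-hydroxypropanoate
Product: 19 methyl (2R)-3-{2,4-difluoro-6-methoxy-5-[(2R)-5-methyl-2-(prop-1-en-2-yl)hex-5-en-1-yl]-3-(trimethylsilyl)phenyl}-2-(methoxymethoxy)propanoate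
Conditions: MeOCH2Cl (3 equiv), i-Pr2NEt (4 equiv), CH2Cl2, 0 °C → rt
Reagents that add atoms: chloromethyl methyl ether, COCCl
Why: MOM protection under amine-base conditions should cap the secondary oxygen with a non-migrating acetal before the tertiary hydroxyl exists, and the weak base does not epimerise the α-centre of the ester.

Step 11
Reactants: 19 methyl (2R)-3-{2,4-difluoro-6-methoxy-5-[(2R)-5-methyl-2-(prop-1-en-2-yl)hex-5-en-1-yl]-3-(trimethylsilyl)phenyl}-2-(methoxymethoxy)propanoate
Product: 20 (3R)-4-{2,4-difluoro-6-methoxy-5-[(2R)-5-methyl-2-(prop-1-en-2-yl)hex-5-en-1-yl]-3-(trimethylsilyl)phenyl}-3-(methoxymethoxy)-2-methylbutan-2-ol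
Conditions: MeMgBr (3.5 equiv), THF, 0 °C
Reagents that add atoms: methylmagnesium bromide, C[Mg]Br
Why: Double Grignard addition to the ester should create the gem-dimethyl carbinol (the future C2), which gives the free tertiary and protected secondary oxygen pattern needed for ring closure.

Step 12
Reactants: 20 (3R)-4-{2,4-difluoro-6-methoxy-5-[(2R)-5-methyl-2-(prop-1-en-2-yl)hex-5-en-1-yl]-3-(trimethylsilyl)phenyl}-3-(methoxymethoxy)-2-methylbutan-2-ol
Product: 21 (3R)-4-{4,6-difluoro-2-methoxy-3-[(2R)-5-methyl-2-(prop-1-en-2-yl)hex-5-en-1-yl]phenyl}-3-(methoxymethoxy)-2-methylbutan-2-ol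
Conditions: Bu4NF·3H2O (1.5 equiv), THF, rt
Reagents that add atoms: none
Why: Fluoride should attack silicon and the aryl anion, stabilised by two ortho fluorines, is protonated by the hydrate water (protodesilylation), unmasking C8–H while the MOM ether, the alcohol and the alkenes stay inert.

Step 13
Reactants: 21 (3R)-4-{4,6-difluoro-2-methoxy-3-[(2R)-5-methyl-2-(prop-1-en-2-yl)hex-5-en-1-yl]phenyl}-3-(methoxymethoxy)-2-methylbutan-2-ol; 9 N-methoxy-3-(methoxymethoxy)-N-methylbenzamide
Product: 23 {2,6-difluoro-3-[(2R)-3-hydroxy-2-(methoxymethoxy)-3-methylbutyl]-4-methoxy-5-[(2R)-5-methyl-2-(prop-1-en-2-yl)hex-5-en-1-yl]phenyl}[3-(methoxymethoxy)phenyl]methanone, via dilithio species 22 (not isolated)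
Conditions: n-BuLi (2.1 equiv), THF, −78 °C; 9 (1.3 equiv), −78 → −30 °C; aq. NH4Cl
Reagents that add atoms: none
Why: The first equivalent of n-BuLi should form the alkoxide and the second remove the only ring hydrogen, acidified by two flanking fluorines, and the aryllithium adds to the amide to give a chelated tetrahedral adduct that releases the ketone only on work-up (Weinreb ketone synthesis), so neither over-addition nor premature ring closure can occur.

Step 14
Reactants: 23 {2,6-difluoro-3-[(2R)-3-hydroxy-2-(methoxymethoxy)-3-methylbutyl]-4-methoxy-5-[(2R)-5-methyl-2-(prop-1-en-2-yl)hex-5-en-1-yl]phenyl}[3-(methoxymethoxy)phenyl]methanone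
Product: 25 {(3R)-7-fluoro-5-methoxy-3-(methoxymethoxy)-2,2-dimethyl-6-[(2R)-5-methyl-2-(prop-1-en-2-yl)hex-5-en-1-yl]chroman-8-yl}[3-(methoxymethoxy)phenyl]methanone, via potassium alkoxide 24 (not isolated)
Conditions: KN(SiMe3)2 (1.1 equiv), THF, 0 °C; then DMF cosolvent, rt, 0.02 M
Reagents that add atoms: none
Why: KN(SiMe3)2 deprotonates the tertiary hydroxyl, the alkoxide adds to C8a to give a Meisenheimer anion whose charge is spread onto the C8 carbonyl oxygen, and loss of fluoride restores the aromatic ring. The closest known reaction type is the intramolecular SNAr etherification of ortho-fluoroaryl ketones by alkoxides to give chromans and related benzo-fused ethers. The pyran ring closes in a 6-exo-trig mode onto the aromatic carbon. No stereocentre is formed, and C3 and the side-chain centre carry no acidic hydrogen and are not touched. The step needs site selectivity between the two fluorines and between the two oxygens of the chain: only C8a lies within reach of the tether (C5 bears the poor leaving group OMe and C7 is out of range), and the MOM acetal on the secondary oxygen, which cannot migrate to the neighbouring alkoxide, forces closure through the tertiary oxygen to the six-membered ring instead of a dihydrobenzofuran. High dilution should suppress intermolecular substitution, and the ketone is non-enolisable and flanked only by small fluorines, so the base has nothing else to attack.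

Step 15
Reactants: 25 {(3R)-7-fluoro-5-methoxy-3-(methoxymethoxy)-2,2-dimethyl-6-[(2R)-5-methyl-2-(prop-1-en-2-yl)hex-5-en-1-yl]chroman-8-yl}[3-(methoxymethoxy)phenyl]methanone
Product: 27 {(3R)-7-hydroxy-5-methoxy-3-(methoxymethoxy)-2,2-dimethyl-6-[(2R)-5-methyl-2-(prop-1-en-2-yl)hex-5-en-1-yl]chroman-8-yl}[3-(methoxymethoxy)phenyl]methanone, via sulfonylethyl aryl ether 26 (not isolated)
Conditions: MeSO2CH2CH2OH (3 equiv), NaH (6 equiv), DMF, 0 → 50 °C; aq. NH4Cl
Reagents that add atoms: 2-(methylsulfonyl)ethanol, CS(=O)(=O)CCO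
Why: The primary alkoxide should displace the remaining fluorine ortho to the ketone (SNAr) and the β-sulfonylethyl ether then undergoes E1cB elimination under the same basic conditions, so the sulfonyl alcohol acts as a hydroxide surrogate and the C7 phenoxide is released in one flask.

Step 16
Reactants: 27 {(3R)-7-hydroxy-5-methoxy-3-(methoxymethoxy)-2,2-dimethyl-6-[(2R)-5-methyl-2-(prop-1-en-2-yl)hex-5-en-1-yl]chroman-8-yl}[3-(methoxymethoxy)phenyl]methanone
Product: 28 {(3R)-3,7-dihydroxy-5-methoxy-2,2-dimethyl-6-[(2R)-5-methyl-2-(prop-1-en-2-yl)hex-5-en-1-yl]chroman-8-yl}(3-hydroxyphenyl)methanone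
Conditions: ZnBr2 (3 equiv), n-PrSH (6 equiv), CH2Cl2, 0 °C, short reaction time
Reagents that add atoms: none
Why: ZnBr2 should activate each methoxymethyl acetal and the thiol takes up the methoxymethyl group (Lewis acid-promoted acetal exchange), freeing the C3 alcohol and the ring B phenol within minutes at 0 °C without the protic acid that could add the C7 phenol across the neighbouring isopropenyl group.

Compound list
1 | (1S,4R)-1-methyl-4-(prop-1-en-2-yl)cyclohex-2-en-1-ol | C[C@@]1(O)C=C[C@@H](CC1)C(C)=C | starting material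
2 | (1R,2S,5S,6R)-2-methyl-5-(prop-1-en-2-yl)-7-oxabicyclo[4.1.0]heptan-2-ol (epoxide cis to OH) | C[C@@]1(O)[C@@H]2O[C@@H]2[C@@H](CC1)C(C)=C | intermediate
3 | (2S)-5-oxo-2-(prop-1-en-2-yl)hexanal | CC(=O)CC[C@H](C=O)C(C)=C | intermediate
4 | (5S)-6-hydroxy-5-(prop-1-en-2-yl)hexan-2-one | CC(=O)CC[C@H](CO)C(C)=C | intermediate
5 | (2S)-5-methyl-2-(prop-1-en-2-yl)hex-5-en-1-ol | C=C(C)CC[C@H](CO)C(C)=C | intermediate
6 | (2S)-5-methyl-2-(prop-1-en-2-yl)hex-5-en-1-yl trifluoromethanesulfonate | C=C(C)CC[C@H](COS(=O)(=O)C(F)(F)F)C(C)=C | intermediate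
7 | methyl 3-hydroxybenzoate | COC(=O)c1cccc(O)c1 | starting material
8 | methyl 3-(methoxymethoxy)benzoate | COCOc1cccc(c1)C(=O)OC | intermediate
9 | N-methoxy-3-(methoxymethoxy)-N-methylbenzamide | COCOc1cccc(c1)C(=O)N(C)OC | intermediate
10 | 3,5-difluoroanisole | COc1cc(F)cc(F)c1 | starting material
11 | (2,6-difluoro-4-methoxyphenyl)lithium | COc1cc(F)c([Li])c(F)c1 | intermediate
12 | (2,6-difluoro-4-methoxyphenyl)trimethylsilane | COc1cc(F)c([Si](C)(C)C)c(F)c1 | intermediate
13 | [2,4-difluoro-6-methoxy-3-(trimethylsilyl)phenyl]lithium | COc1cc(F)c([Si](C)(C)C)c(F)c1[Li] | intermediate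
14 | {2,6-difluoro-4-methoxy-3-[(2R)-5-methyl-2-(prop-1-en-2-yl)hex-5-en-1-yl]phenyl}trimethylsilane | C=C(C)CC[C@H](Cc1c(OC)cc(F)c([Si](C)(C)C)c1F)C(=C)C | intermediate
15 | methyl (2R)-oxirane-2-carboxylate | COC(=O)[C@H]1CO1 | starting material
16 | {2,4-difluoro-6-methoxy-5-[(2R)-5-methyl-2-(prop-1-en-2-yl)hex-5-en-1-yl]-3-(trimethylsilyl)phenyl}lithium | C=C(C)CC[C@H](Cc1c(OC)c([Li])c(F)c([Si](C)(C)C)c1F)C(=C)C | intermediate
17 | {2,4-difluoro-6-methoxy-5-[(2R)-5-methyl-2-(prop-1-en-2-yl)hex-5-en-1-yl]-3-(trimethylsilyl)phenyl}magnesium bromide | C=C(C)CC[C@H](Cc1c(OC)c([Mg]Br)c(F)c([Si](C)(C)C)c1F)C(=C)C | intermediate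
18 | methyl (2R)-3-{2,4-difluoro-6-methoxy-5-[(2R)-5-methyl-2-(prop-1-en-2-yl)hex-5-en-1-yl]-3-(trimethylsilyl)phenyl}-2-hydroxypropanoate | C=C(C)CC[C@H](Cc1c(OC)c(C[C@@H](O)C(=O)OC)c(F)c([Si](C)(C)C)c1F)C(=C)C | intermediate
19 | methyl (2R)-3-{2,4-difluoro-6-methoxy-5-[(2R)-5-methyl-2-(prop-1-en-2-yl)hex-5-en-1-yl]-3-(trimethylsilyl)phenyl}-2-(methoxymethoxy)propanoate | C=C(C)CC[C@H](Cc1c(OC)c(C[C@@H](OCOC)C(=O)OC)c(F)c([Si](C)(C)C)c1F)C(=C)C | intermediate
20 | (3R)-4-{2,4-difluoro-6-methoxy-5-[(2R)-5-methyl-2-(prop-1-en-2-yl)hex-5-en-1-yl]-3-(trimethylsilyl)phenyl}-3-(methoxymethoxy)-2-methylbutan-2-ol | C=C(C)CC[C@H](Cc1c(OC)c(C[C@@H](OCOC)C(C)(C)O)c(F)c([Si](C)(C)C)c1F)C(=C)C | intermediate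
21 | (3R)-4-{4,6-difluoro-2-methoxy-3-[(2R)-5-methyl-2-(prop-1-en-2-yl)hex-5-en-1-yl]phenyl}-3-(methoxymethoxy)-2-methylbutan-2-ol | C=C(C)CC[C@H](Cc1c(OC)c(C[C@@H](OCOC)C(C)(C)O)c(F)cc1F)C(=C)C | intermediate
22 | dilithio derivative of 21 (lithium alkoxide at the tertiary oxygen, lithium on the ring carbon between the fluorines) | C=C(C)CC[C@H](Cc1c(OC)c(C[C@@H](OCOC)C(C)(C)O[Li])c(F)c([Li])c1F)C(=C)C | intermediate
23 | {2,6-difluoro-3-[(2R)-3-hydroxy-2-(methoxymethoxy)-3-methylbutyl]-4-methoxy-5-[(2R)-5-methyl-2-(prop-1-en-2-yl)hex-5-en-1-yl]phenyl}[3-(methoxymethoxy)phenyl]methanone | C=C(C)CC[C@H](Cc1c(F)c(C(=O)c2cccc(OCOC)c2)c(F)c(C[C@@H](OCOC)C(C)(C)O)c1OC)C(=C)C | intermediate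
24 | potassium alkoxide of 23 (at the tertiary oxygen) | C=C(C)CC[C@H](Cc1c(F)c(C(=O)c2cccc(OCOC)c2)c(F)c(C[C@@H](OCOC)C(C)(C)O[K])c1OC)C(=C)C | intermediate
25 | {(3R)-7-fluoro-5-methoxy-3-(methoxymethoxy)-2,2-dimethyl-6-[(2R)-5-methyl-2-(prop-1-en-2-yl)hex-5-en-1-yl]chroman-8-yl}[3-(methoxymethoxy)phenyl]methanone | C=C(C)CC[C@H](Cc1c(F)c(C(=O)c2cccc(OCOC)c2)c2c(c1OC)C[C@@H](OCOC)C(C)(C)O2)C(=C)C | intermediate
26 | {(3R)-5-methoxy-3-(methoxymethoxy)-2,2-dimethyl-6-[(2R)-5-methyl-2-(prop-1-en-2-yl)hex-5-en-1-yl]-7-[2-(methylsulfonyl)ethoxy]chroman-8-yl}[3-(methoxymethoxy)phenyl]methanone | C=C(C)CC[C@H](Cc1c(OCCS(C)(=O)=O)c(C(=O)c2cccc(OCOC)c2)c2c(c1OC)C[C@@H](OCOC)C(C)(C)O2)C(=C)C | intermediate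
27 | {(3R)-7-hydroxy-5-methoxy-3-(methoxymethoxy)-2,2-dimethyl-6-[(2R)-5-methyl-2-(prop-1-en-2-yl)hex-5-en-1-yl]chroman-8-yl}[3-(methoxymethoxy)phenyl]methanone | C=C(C)CC[C@H](Cc1c(O)c(C(=O)c2cccc(OCOC)c2)c2c(c1OC)C[C@@H](OCOC)C(C)(C)O2)C(=C)C | intermediate
28 | {(3R)-3,7-dihydroxy-5-methoxy-2,2-dimethyl-6-[(2R)-5-methyl-2-(prop-1-en-2-yl)hex-5-en-1-yl]chroman-8-yl}(3-hydroxyphenyl)methanone (CNP0307300.2) | C=C(C)CC[C@H](Cc1c(O)c(C(=O)c2cccc(O)c2)c2c(c1OC)C[C@@H](O)C(C)(C)O2)C(=C)C | target

Total step count: 16. Longest linear sequence: 13 steps (steps 1–4, then 8–16, from 1 to 28). The arene branch from 10 runs 10 steps and the amide branch from 7 joins at step 13.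

Steps most likely to fail

Step 14 (key step). The di-ortho-substituted benzoyl group may twist out of the plane of ring A, so that addition of the hindered tertiary alkoxide to C8a becomes slow and intermolecular substitution or base-induced decomposition takes over. The fallback closes the same ring under activation by a planar, stronger acceptor and builds the ketone afterwards; it sets out from 21 and returns at 25. Compound 21 would be dilithiated as in step 13 but quenched with DMF to give 2,6-difluoro-3-[(2R)-3-hydroxy-2-(methoxymethoxy)-3-methylbutyl]-4-methoxy-5-[(2R)-5-methyl-2-(prop-1-en-2-yl)hex-5-en-1-yl]benzaldehyde F1. KOt-Bu in THF at 0 °C should then effect the SNAr ring closure to (3R)-7-fluoro-5-methoxy-3-(methoxymethoxy)-2,2-dimethyl-6-[(2R)-5-methyl-2-(prop-1-en-2-yl)hex-5-en-1-yl]chromane-8-carbaldehyde F2. Addition of 3-(methoxymethoxy)phenylmagnesium bromide would give the diaryl carbinol {(3R)-7-fluoro-5-methoxy-3-(methoxymethoxy)-2,2-dimethyl-6-[(2R)-5-methyl-2-(prop-1-en-2-yl)hex-5-en-1-yl]chroman-8-yl}[3-(methoxymethoxy)phenyl]methanol F3 as a mixture of carbinol epimers, and Dess–Martin periodinane oxidation would deliver 25.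

Step 8. Alkylation may be outrun by loss of LiF from the ortho-fluoroaryllithium (aryne formation) or by attack of the aryllithium at sulfur of the β-branched triflate. The fallback reverses the polarity of the coupling; it sets out from 12 and 5 and returns at 14. Compound 12 would be lithiated as in step 8 and quenched with iodine to give (2,6-difluoro-3-iodo-4-methoxyphenyl)trimethylsilane F4. Alcohol 5 would be converted with I2, PPh3 and imidazole into (3S)-3-(iodomethyl)-2,6-dimethylhepta-1,6-diene F5, and zinc dust with LiCl in THF would turn this into [(2S)-5-methyl-2-(prop-1-en-2-yl)hex-5-en-1-yl]zinc iodide F6. Negishi coupling of F4 with F6 under Pd(OAc)2 and SPhos should give 14.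

Step 15. Substitution at C7, hindered by the C6 chain and less activated once C8a carries oxygen, may stall, or the liberated phenoxide may be re-alkylated by methyl vinyl sulfone. The fallback separates substitution from unmasking and uses a transition-metal deprotection; it sets out from 25 and returns at 27. Sodium allyloxide (allyl alcohol, NaH, DMF) should displace the fluoride to give {(3R)-7-(allyloxy)-5-methoxy-3-(methoxymethoxy)-2,2-dimethyl-6-[(2R)-5-methyl-2-(prop-1-en-2-yl)hex-5-en-1-yl]chroman-8-yl}[3-(methoxymethoxy)phenyl]methanone F7, which cannot undergo Claisen rearrangement because both ortho positions and the para position are substituted. Deallylation with catalytic Pd(PPh3)4 and morpholine in THF would give 27.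

Further compounds
F1 | step 14 | 2,6-difluoro-3-[(2R)-3-hydroxy-2-(methoxymethoxy)-3-methylbutyl]-4-methoxy-5-[(2R)-5-methyl-2-(prop-1-en-2-yl)hex-5-en-1-yl]benzaldehyde | C=C(C)CC[C@H](Cc1c(F)c(C=O)c(F)c(C[C@@H](OCOC)C(C)(C)O)c1OC)C(=C)C
F2 | step 14 | (3R)-7-fluoro-5-methoxy-3-(methoxymethoxy)-2,2-dimethyl-6-[(2R)-5-methyl-2-(prop-1-en-2-yl)hex-5-en-1-yl]chromane-8-carbaldehyde | C=C(C)CC[C@H](Cc1c(F)c(C=O)c2c(c1OC)C[C@@H](OCOC)C(C)(C)O2)C(=C)C
F3 | step 14 | {(3R)-7-fluoro-5-methoxy-3-(methoxymethoxy)-2,2-dimethyl-6-[(2R)-5-methyl-2-(prop-1-en-2-yl)hex-5-en-1-yl]chroman-8-yl}[3-(methoxymethoxy)phenyl]methanol (carbinol epimers) | C=C(C)CC[C@H](Cc1c(F)c(C(O)c2cccc(OCOC)c2)c2c(c1OC)C[C@@H](OCOC)C(C)(C)O2)C(=C)C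
F4 | step 8 | (2,6-difluoro-3-iodo-4-methoxyphenyl)trimethylsilane | COc1cc(F)c([Si](C)(C)C)c(F)c1I
F5 | step 8 | (3S)-3-(iodomethyl)-2,6-dimethylhepta-1,6-diene | C=C(C)CC[C@H](CI)C(C)=C
F6 | step 8 | [(2S)-5-methyl-2-(prop-1-en-2-yl)hex-5-en-1-yl]zinc iodide | C=C(C)CC[C@H](C[Zn]I)C(C)=C
F7 | step 15 | {(3R)-7-(allyloxy)-5-methoxy-3-(methoxymethoxy)-2,2-dimethyl-6-[(2R)-5-methyl-2-(prop-1-en-2-yl)hex-5-en-1-yl]chroman-8-yl}[3-(methoxymethoxy)phenyl]methanone | C=C(C)CC[C@H](Cc1c(OCC=C)c(C(=O)c2cccc(OCOC)c2)c2c(c1OC)C[C@@H](OCOC)C(C)(C)O2)C(=C)C
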